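**Plan**
Handle: in the tetrahydrofuran (O1, C2, C3, C4, C5) the ether carbon C2 is bonded directly to the tertiary carbinol C3, and the C3 hydroxyl is cis to the carbon chain on C2. A (Z)-γ-alkoxyallylboron unit hung on O1 and delivered to a C3 methyl ketone leaves exactly this pattern.
Cuts (retro): C2'–C3' of the hydroxycyclohexanedione (Dieckmann), then C1'–C2' (alkylzinc plus thioester), then C2–C3 of the tetrahydrofuran (allyl transfer), then O1–C(allenyl) and C5–C(dienyl).
Forward: dienyl iodide plus a C4 Weinreb amide give an enone; reduction sets C5; the O-allenyl methyl ketone closes the tetrahydrofuran in step 11; the vinyl group is then extended with a glutamate-derived thioester and the six-membered ring is closed last.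
Stereochemistry: C5 by CBS reduction; C2 and C3 by the chair allylboration, relayed from C5; C4' from L-glutamic acid (retention on diazotisation); the E alkene by syn carboalumination.

Key step: step 11

Remarks on the chemistry: atoms are labelled O1, C2–C5 in the tetrahydrofuran and C1'–C6' in the cyclohexane ring (C2' carries the CH2 link, C4' the hydroxyl). The target is treated as the drawn enol form of a 2-alkyl-4-hydroxycyclohexane-1,3-dione, whose tautomers interconvert. Conjugate acid–base partners of numbered compounds (alkoxides, carboxylates, enolates) and adducts that last only until work-up carry no number of their own, the borinate of step 11 excepted. Ethyl (3S)-3-hydroxybutanoate and L-glutamic acid 5-benzyl ester are taken as commercial; the butanoate stereocentre only keeps intermediates 7–15 single diastereomers and is erased in step 10.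

**Route**

Step 1
Reactants: 1 6-methylhept-5-en-2-one
Product: 3 6-methylhept-5-en-1-yne, via enol phosphate 2 (not isolated)
Conditions: LiN(i-Pr)2 (1.05 equiv), THF, −78 °C; ClP(O)(OEt)2, −78 °C → rt; LiN(i-Pr)2 (2.3 equiv), −78 °C → rt; H2O
Reagents that add atoms: none
Why: The kinetic enolate forms on the methyl side, is trapped on oxygen and loses diethyl phosphate under excess amide base, the established enol phosphate route from methyl ketones to terminal alkynes, which leaves the trisubstituted alkene alone.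

Step 2
Reactants: 3 6-methylhept-5-en-1-yne
Product: 5 (1E)-1-iodo-2,6-dimethylhepta-1,5-diene, via alkenylalane 4 (not isolated)
Conditions: Me3Al (2 equiv), Cp2ZrCl2 (0.25 equiv), CH2Cl2, 0 °C → rt; then I2, THF, −30 → 0 °C
Reagents that add atoms: trimethylaluminium, C[Al](C)C; iodine, II
Why: Negishi carboalumination adds methyl and aluminium syn across the alkyne with aluminium at the terminus, and iodinolysis with retention gives the E vinyl iodide; the isolated trisubstituted alkene does not react.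

Step 3
Reactants: 6 ethyl (3S)-3-hydroxybutanoate
Product: 7 ethyl (3S)-3-[(tert-butyldiphenylsilyl)oxy]butanoate
Conditions: t-BuPh2SiCl, imidazole, DMF, rt
Reagents that add atoms: tert-butyl(chloro)diphenylsilane, CC(C)(C)[Si](Cl)(c1ccccc1)c1ccccc1
Why: Routine silylation of a secondary alcohol; the bulky silyl group is chosen because it should neither migrate to the neighbouring alkoxide in step 7 nor be lost to KOtBu in step 8.

Step 4
Reactants: 7 ethyl (3S)-3-[(tert-butyldiphenylsilyl)oxy]butanoate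
Product: 8 (3S)-3-[(tert-butyldiphenylsilyl)oxy]-N-methoxy-N-methylbutanamide
Conditions: MeNH(OMe)·HCl, i-PrMgCl, THF, −20 → 0 °C
Reagents that add atoms: N,O-dimethylhydroxylamine hydrochloride, CNOC.Cl
Why: Weinreb amide formation from an ester with the chloromagnesium amide is standard, and the low temperature keeps the β-silyloxy ester from eliminating.

Step 5
Reactants: 5 (1E)-1-iodo-2,6-dimethylhepta-1,5-diene; 8 (3S)-3-[(tert-butyldiphenylsilyl)oxy]-N-methoxy-N-methylbutanamide
Product: 10 (2S,5E)-2-[(tert-butyldiphenylsilyl)oxy]-6,10-dimethylundeca-5,9-dien-4-one, via vinyllithium 9 (not isolated)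
Conditions: 5, t-BuLi (2 equiv per iodide), Et2O, −78 °C; then 8, −78 → 0 °C; H2O
Reagents that add atoms: none
Why: Iodine–lithium exchange keeps the alkene geometry and the vinyllithium adds only once because the chelated tetrahedral adduct persists until work-up (Weinreb ketone synthesis).

Step 6
Reactants: 10 (2S,5E)-2-[(tert-butyldiphenylsilyl)oxy]-6,10-dimethylundeca-5,9-dien-4-one
Product: 11 (2S,4R,5E)-2-[(tert-butyldiphenylsilyl)oxy]-6,10-dimethylundeca-5,9-dien-4-ol
Conditions: (S)-Me-CBS oxazaborolidine [(3aS)-1-methyl-3,3-diphenyltetrahydro-1H,3H-pyrrolo[1,2-c][1,3,2]oxazaborole] (0.2 equiv), catecholborane, toluene, −78 °C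
Reagents that add atoms: none
Why: Corey–Bakshi–Shibata reduction: with the β,β-disubstituted alkenyl group as the large and the CH2 group as the small substituent, the (S)-oxazaborolidine should deliver hydride to the face that gives the 4R allylic alcohol (the future C5), the remote silyloxy centre having little say.

Step 7
Reactants: 11 (2S,4R,5E)-2-[(tert-butyldiphenylsilyl)oxy]-6,10-dimethylundeca-5,9-dien-4-ol; 12 propargyl bromide
Product: 13 tert-butyl{[(2S,4R,5E)-6,10-dimethyl-4-(prop-2-yn-1-yloxy)undeca-5,9-dien-2-yl]oxy}diphenylsilane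
Conditions: NaH, Bu4NI (cat.), THF, 0 °C → rt
Reagents that add atoms: propargyl bromide (12), C#CCBr
Why: Williamson ether synthesis of the sodium alkoxide with a reactive propargylic bromide, which does not touch C5.

Step 8
Reactants: 13 tert-butyl{[(2S,4R,5E)-6,10-dimethyl-4-(prop-2-yn-1-yloxy)undeca-5,9-dien-2-yl]oxy}diphenylsilane
Product: 14 tert-butyl{[(2S,4R,5E)-6,10-dimethyl-4-(propa-1,2-dien-1-yloxy)undeca-5,9-dien-2-yl]oxy}diphenylsilane
Conditions: KOtBu (0.3 equiv), THF, rt
Reagents that add atoms: none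
Why: Base-catalysed propargyl-to-allenyl ether isomerisation stops at the alkoxyallene under these mild conditions, and the ketone is still masked as a silyl ether so that nothing else in the molecule is base-labile.

Step 9
Reactants: 14 tert-butyl{[(2S,4R,5E)-6,10-dimethyl-4-(propa-1,2-dien-1-yloxy)undeca-5,9-dien-2-yl]oxy}diphenylsilane
Product: 15 (2S,4R,5E)-6,10-dimethyl-4-(propa-1,2-dien-1-yloxy)undeca-5,9-dien-2-ol
Conditions: Bu4NF, THF, rt
Reagents that add atoms: none
Why: Fluoride desilylation, to which alkoxyallenes are inert.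

Step 10
Reactants: 15 (2S,4R,5E)-6,10-dimethyl-4-(propa-1,2-dien-1-yloxy)undeca-5,9-dien-2-ol
Product: 16 (4R,5E)-6,10-dimethyl-4-(propa-1,2-dien-1-yloxy)undeca-5,9-dien-2-one
Conditions: Dess–Martin periodinane, NaHCO3, CH2Cl2, 0 °C → rt; chromatography on Et3N-deactivated silica
Reagents that add atoms: none
Why: Dess–Martin oxidation at buffered neutral pH gives the methyl ketone without hydrolysing the acid-labile allenyl ether or eliminating the β-alkoxy group.

Step 11
Reactants: 16 (4R,5E)-6,10-dimethyl-4-(propa-1,2-dien-1-yloxy)undeca-5,9-dien-2-one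
Product: 19 (2S,3S,5R)-5-[(1E)-2,6-dimethylhepta-1,5-dien-1-yl]-2-ethenyl-3-methyloxolan-3-ol, via allylborane 17 (not isolated), via borinate 18 (not isolated)
Conditions: (c-C6H11)2BH (1.05 equiv; made from cyclohexene and BH3·SMe2, THF, 0 °C), added in portions to 16, THF, −20 → 0 °C; then HOCH2CH2NH2, Et2O, rt
Reagents that add atoms: none
Why: Proposed new method: the dialkylborane should add across the unsubstituted terminal C=C of the allenyl ether, boron on the CH2 terminus and hydride on the central carbon from the side away from oxygen, to give the (Z)-γ-alkoxyallylborane 17, whose boron then binds the ketone oxygen while the oxygen-bearing γ-carbon C2 is delivered to C3 through a closed six-membered chair. The closest known reactions are the kinetic hydroboration of monosubstituted allenes to (Z)-allyldialkylboranes and the intramolecular allylboration of carbonyl groups by tethered γ-alkoxyallylboron reagents, which gives 2-vinyl-3-hydroxy cyclic ethers. The tetrahydrofuran closes in a 5-exo-trig mode, fused to the chair along the forming C2–C3 bond. C2 and C3 are set together: the Z geometry holds O1 axial, so the tether carbon C4 must sit equatorial and the methyl group axial, which puts the vinyl group and the new hydroxyl cis; the sense relative to C5 is relayed by the dienyl group, which should take the convex face of the fused transition state, trans to the vinyl group and cis to the methyl group. The step needs hydroboration of the allene before reduction of the ketone or attack on the trisubstituted alkenes, boron at the terminal and not the central allene carbon, and retention of the Z geometry until transfer; the high rate of allene hydroboration by dicyclohexylborane at low temperature, the bulk of the reagent, portionwise addition of one equivalent and the immediate intramolecular trap should secure these. The medium is neutral, which spares the base-sensitive β-alkoxy ketone.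

Step 12
Reactants: 19 (2S,3S,5R)-5-[(1E)-2,6-dimethylhepta-1,5-dien-1-yl]-2-ethenyl-3-methyloxolan-3-ol
Product: 20 {[(2S,3S,5R)-5-[(1E)-2,6-dimethylhepta-1,5-dien-1-yl]-2-ethenyl-3-methyloxolan-3-yl]oxy}triethylsilane
Conditions: Et3SiOTf, 2,6-lutidine, CH2Cl2, −78 → 0 °C
Reagents that add atoms: triethylsilyl trifluoromethanesulfonate, CC[Si](CC)(CC)OS(=O)(=O)C(F)(F)F
Why: Silyl triflate silylation copes with the hindered tertiary alcohol, and the ether keeps the alkoxide from displacing the later iodide or adding to the later ketone.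

Step 13
Reactants: 20 {[(2S,3S,5R)-5-[(1E)-2,6-dimethylhepta-1,5-dien-1-yl]-2-ethenyl-3-methyloxolan-3-yl]oxy}triethylsilane
Product: 22 2-[(2S,3S,5R)-5-[(1E)-2,6-dimethylhepta-1,5-dien-1-yl]-3-methyl-3-[(triethylsilyl)oxy]oxolan-2-yl]ethan-1-ol, via alkylborane 21 (not isolated)
Conditions: 9-BBN, THF, 0 °C → rt; then NaOH, H2O2, 0 °C
Reagents that add atoms: hydrogen peroxide, OO
Why: Brown hydroboration–oxidation: 9-BBN reacts with the monosubstituted vinyl group far faster than with the two trisubstituted alkenes and places boron on the terminal carbon.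

Step 14
Reactants: 22 2-[(2S,3S,5R)-5-[(1E)-2,6-dimethylhepta-1,5-dien-1-yl]-3-methyl-3-[(triethylsilyl)oxy]oxolan-2-yl]ethan-1-ol
Product: 23 {[(2S,3S,5R)-5-[(1E)-2,6-dimethylhepta-1,5-dien-1-yl]-2-(2-iodoethyl)-3-methyloxolan-3-yl]oxy}triethylsilane
Conditions: PPh3, I2, imidazole, CH2Cl2, 0 °C → rt
Reagents that add atoms: iodine, II
Why: Appel-type iodination converts the primary alcohol into the iodide by SN2 displacement of the oxyphosphonium group under near-neutral conditions.

Step 15
Reactants: 24 L-glutamic acid 5-benzyl ester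
Product: 27 (2S)-5-(benzyloxy)-2-hydroxy-5-oxopentanoic acid, via diazonium carboxylate 25 (not isolated), via alpha-lactone 26 (not isolated)
Conditions: NaNO2, 1 M H2SO4, H2O/dioxane, 0 °C → rt
Reagents that add atoms: water, O
Why: Diazotisation of an α-amino acid gives the α-hydroxy acid with net retention (double inversion through the α-lactone), so C4' keeps the L configuration, and the benzyl ester keeps the side-chain carboxyl from lactonising.

Step 16
Reactants: 27 (2S)-5-(benzyloxy)-2-hydroxy-5-oxopentanoic acid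
Product: 28 5-benzyl 1-methyl (2S)-2-hydroxypentanedioate
Conditions: MeI, KHCO3, DMF, rt
Reagents that add atoms: iodomethane, CI
Why: SN2 alkylation of the potassium carboxylate esterifies the acid selectively, the weak base leaving the hydroxyl group and the benzyl ester alone.

Step 17
Reactants: 28 5-benzyl 1-methyl (2S)-2-hydroxypentanedioate
Product: 29 5-benzyl 1-methyl (2S)-2-[(tert-butyldimethylsilyl)oxy]pentanedioate
Conditions: t-BuMe2SiCl, imidazole, DMF, rt
Reagents that add atoms: tert-butyl(chloro)dimethylsilane, CC(C)(C)[Si](C)(C)Cl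
Why: Standard silylation of an α-hydroxy ester.

Step 18
Reactants: 29 5-benzyl 1-methyl (2S)-2-[(tert-butyldimethylsilyl)oxy]pentanedioate
Product: 30 (4S)-4-[(tert-butyldimethylsilyl)oxy]-5-methoxy-5-oxopentanoic acid
Conditions: H2 (1 atm), Pd/C, EtOAc, rt
Reagents that add atoms: none
Why: Hydrogenolysis cleaves only the benzyl ester and frees the side-chain acid.

Step 19
Reactants: 30 (4S)-4-[(tert-butyldimethylsilyl)oxy]-5-methoxy-5-oxopentanoic acid
Product: 31 methyl (2S)-2-[(tert-butyldimethylsilyl)oxy]-5-(ethylsulfanyl)-5-oxopentanoate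
Conditions: EtSH, DCC, 4-(dimethylamino)pyridine (cat.), CH2Cl2, 0 °C → rt
Reagents that add atoms: ethanethiol, CCS
Why: Steglich-type carbodiimide coupling gives the S-ethyl thioester, the activated carboxyl being remote from the stereocentre.

Step 20
Reactants: 23 {[(2S,3S,5R)-5-[(1E)-2,6-dimethylhepta-1,5-dien-1-yl]-2-(2-iodoethyl)-3-methyloxolan-3-yl]oxy}triethylsilane; 31 methyl (2S)-2-[(tert-butyldimethylsilyl)oxy]-5-(ethylsulfanyl)-5-oxopentanoate
Product: 33 methyl (2S)-2-[(tert-butyldimethylsilyl)oxy]-7-[(2S,3S,5R)-5-[(1E)-2,6-dimethylhepta-1,5-dien-1-yl]-3-methyl-3-[(triethylsilyl)oxy]oxolan-2-yl]-5-oxoheptanoate, via alkylzinc iodide 32 (not isolated)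
Conditions: 23, Zn dust (activated by BrCH2CH2Br and Me3SiCl), THF/N,N-dimethylacetamide, 40 °C; then 31 (1.5 equiv), PdCl2(PPh3)2 (10 mol %), toluene, rt
Reagents that add atoms: none
Why: Fukuyama coupling: zinc inserts into the primary C–I bond and the alkylzinc iodide is acylated by the thioester under palladium catalysis, a ketone synthesis that leaves the methyl ester, silyl ethers and alkenes alone; zinc is γ to the ring oxygen, so β-elimination is not possible.

Step 21
Reactants: 33 methyl (2S)-2-[(tert-butyldimethylsilyl)oxy]-7-[(2S,3S,5R)-5-[(1E)-2,6-dimethylhepta-1,5-dien-1-yl]-3-methyl-3-[(triethylsilyl)oxy]oxolan-2-yl]-5-oxoheptanoate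
Product: 34 (4S)-4-[(tert-butyldimethylsilyl)oxy]-2-{[(2S,3S,5R)-5-[(1E)-2,6-dimethylhepta-1,5-dien-1-yl]-3-methyl-3-[(triethylsilyl)oxy]oxolan-2-yl]methyl}-3-hydroxycyclohex-2-en-1-one
Conditions: KOtBu (2.2 equiv), THF, 0 °C → rt; then aq. KHSO4 to pH 4
Reagents that add atoms: none
Why: Dieckmann (intramolecular Claisen) condensation of a δ-keto ester: the ketone enolate on the side-chain carbon attacks the methyl ester in a 6-(enolendo)-exo-trig closure, and the resulting 1,3-dione is held as its enolate, which drives the reaction and shields C4' from epimerisation.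

Step 22
Reactants: 34 (4S)-4-[(tert-butyldimethylsilyl)oxy]-2-{[(2S,3S,5R)-5-[(1E)-2,6-dimethylhepta-1,5-dien-1-yl]-3-methyl-3-[(triethylsilyl)oxy]oxolan-2-yl]methyl}-3-hydroxycyclohex-2-en-1-one
Product: 35 (4S)-2-{[(2S,3S,5R)-5-[(1E)-2,6-dimethylhepta-1,5-dien-1-yl]-3-hydroxy-3-methyloxolan-2-yl]methyl}-3,4-dihydroxycyclohex-2-en-1-one
Conditions: HF·pyridine, pyridine, THF, 0 °C → rt
Reagents that add atoms: none
Why: Buffered HF·pyridine removes the tertiary triethylsilyl and the secondary tert-butyldimethylsilyl ether without the strong acid that could dehydrate the tertiary alcohol onto the dione.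

**Compound list**
1 | 6-methylhept-5-en-2-one | CC(=O)CCC=C(C)C | starting material
2 | diethyl 6-methylhepta-1,5-dien-2-yl phosphate | C=C(CCC=C(C)C)OP(=O)(OCC)OCC | intermediate (not isolated)
3 | 6-methylhept-5-en-1-yne | C#CCCC=C(C)C | intermediate
4 | [(1E)-2,6-dimethylhepta-1,5-dien-1-yl]dimethylalane | CC(C)=CCC/C(C)=C/[Al](C)C | intermediate (not isolated)
5 | (1E)-1-iodo-2,6-dimethylhepta-1,5-diene | CC(C)=CCC/C(C)=C/I | intermediate
6 | ethyl (3S)-3-hydroxybutanoate | CCOC(=O)C[C@H](C)O | starting material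
7 | ethyl (3S)-3-[(tert-butyldiphenylsilyl)oxy]butanoate | CCOC(=O)C[C@H](C)O[Si](c1ccccc1)(c1ccccc1)C(C)(C)C | intermediate
8 | (3S)-3-[(tert-butyldiphenylsilyl)oxy]-N-methoxy-N-methylbutanamide | CON(C)C(=O)C[C@H](C)O[Si](c1ccccc1)(c1ccccc1)C(C)(C)C | intermediate
9 | [(1E)-2,6-dimethylhepta-1,5-dien-1-yl]lithium | CC(C)=CCC/C(C)=C/[Li] | intermediate (not isolated)
10 | (2S,5E)-2-[(tert-butyldiphenylsilyl)oxy]-6,10-dimethylundeca-5,9-dien-4-one | CC(C)=CCC/C(C)=C/C(=O)C[C@H](C)O[Si](c1ccccc1)(c1ccccc1)C(C)(C)C | intermediate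
11 | (2S,4R,5E)-2-[(tert-butyldiphenylsilyl)oxy]-6,10-dimethylundeca-5,9-dien-4-ol | CC(C)=CCC/C(C)=C/[C@H](O)C[C@H](C)O[Si](c1ccccc1)(c1ccccc1)C(C)(C)C | intermediate
12 | propargyl bromide (3-bromoprop-1-yne) | C#CCBr | starting material
13 | tert-butyl{[(2S,4R,5E)-6,10-dimethyl-4-(prop-2-yn-1-yloxy)undeca-5,9-dien-2-yl]oxy}diphenylsilane | CC(C)=CCC/C(C)=C/[C@H](OCC#C)C[C@H](C)O[Si](c1ccccc1)(c1ccccc1)C(C)(C)C | intermediate
14 | tert-butyl{[(2S,4R,5E)-6,10-dimethyl-4-(propa-1,2-dien-1-yloxy)undeca-5,9-dien-2-yl]oxy}diphenylsilane | CC(C)=CCC/C(C)=C/[C@H](OC=C=C)C[C@H](C)O[Si](c1ccccc1)(c1ccccc1)C(C)(C)C | intermediate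
15 | (2S,4R,5E)-6,10-dimethyl-4-(propa-1,2-dien-1-yloxy)undeca-5,9-dien-2-ol | CC(C)=CCC/C(C)=C/[C@H](OC=C=C)C[C@H](C)O | intermediate
16 | (4R,5E)-6,10-dimethyl-4-(propa-1,2-dien-1-yloxy)undeca-5,9-dien-2-one | CC(C)=CCC/C(C)=C/[C@H](OC=C=C)CC(C)=O | intermediate (key-step precursor)
17 | (4R,5E)-4-{[(1Z)-3-(dicyclohexylboranyl)prop-1-en-1-yl]oxy}-6,10-dimethylundeca-5,9-dien-2-one | CC(C)=CCC/C(C)=C/[C@H](O/C=C\CB(C1CCCCC1)C1CCCCC1)CC(C)=O | intermediate (not isolated)
18 | (2S,3S,5R)-5-[(1E)-2,6-dimethylhepta-1,5-dien-1-yl]-2-ethenyl-3-methyloxolan-3-yl dicyclohexylborinate | CC(C)=CCC/C(C)=C/[C@H]1C[C@](C)(OB(C2CCCCC2)C2CCCCC2)[C@H](C=C)O1 | intermediate (not isolated)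
19 | (2S,3S,5R)-5-[(1E)-2,6-dimethylhepta-1,5-dien-1-yl]-2-ethenyl-3-methyloxolan-3-ol | CC(C)=CCC/C(C)=C/[C@H]1C[C@](C)(O)[C@H](C=C)O1 | intermediate (key-step product)
20 | {[(2S,3S,5R)-5-[(1E)-2,6-dimethylhepta-1,5-dien-1-yl]-2-ethenyl-3-methyloxolan-3-yl]oxy}triethylsilane | CC(C)=CCC/C(C)=C/[C@H]1C[C@](C)(O[Si](CC)(CC)CC)[C@H](C=C)O1 | intermediate
21 | 9-{2-[(2S,3S,5R)-5-[(1E)-2,6-dimethylhepta-1,5-dien-1-yl]-3-methyl-3-[(triethylsilyl)oxy]oxolan-2-yl]ethyl}-9-borabicyclo[3.3.1]nonane | CC(C)=CCC/C(C)=C/[C@H]1C[C@](C)(O[Si](CC)(CC)CC)[C@H](CCB2C3CCCC2CCC3)O1 | intermediate (not isolated)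
22 | 2-[(2S,3S,5R)-5-[(1E)-2,6-dimethylhepta-1,5-dien-1-yl]-3-methyl-3-[(triethylsilyl)oxy]oxolan-2-yl]ethan-1-ol | CC(C)=CCC/C(C)=C/[C@H]1C[C@](C)(O[Si](CC)(CC)CC)[C@H](CCO)O1 | intermediate
23 | {[(2S,3S,5R)-5-[(1E)-2,6-dimethylhepta-1,5-dien-1-yl]-2-(2-iodoethyl)-3-methyloxolan-3-yl]oxy}triethylsilane | CC(C)=CCC/C(C)=C/[C@H]1C[C@](C)(O[Si](CC)(CC)CC)[C@H](CCI)O1 | intermediate
24 | L-glutamic acid 5-benzyl ester [(2S)-2-amino-5-(benzyloxy)-5-oxopentanoic acid] | N[C@@H](CCC(=O)OCc1ccccc1)C(=O)O | starting material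
25 | (1S)-4-(benzyloxy)-1-carboxylato-4-oxobutane-1-diazonium | N#[N+][C@@H](CCC(=O)OCc1ccccc1)C(=O)[O-] | intermediate (not isolated)
26 | benzyl 3-[(2R)-3-oxooxiran-2-yl]propanoate | O=C1O[C@@H]1CCC(=O)OCc1ccccc1 | intermediate (not isolated)
27 | (2S)-5-(benzyloxy)-2-hydroxy-5-oxopentanoic acid | O[C@@H](CCC(=O)OCc1ccccc1)C(=O)O | intermediate
28 | 5-benzyl 1-methyl (2S)-2-hydroxypentanedioate | O[C@@H](CCC(=O)OCc1ccccc1)C(=O)OC | intermediate
29 | 5-benzyl 1-methyl (2S)-2-[(tert-butyldimethylsilyl)oxy]pentanedioate | CC(C)(C)[Si](C)(C)O[C@@H](CCC(=O)OCc1ccccc1)C(=O)OC | intermediate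
30 | (4S)-4-[(tert-butyldimethylsilyl)oxy]-5-methoxy-5-oxopentanoic acid | CC(C)(C)[Si](C)(C)O[C@@H](CCC(=O)O)C(=O)OC | intermediate
31 | methyl (2S)-2-[(tert-butyldimethylsilyl)oxy]-5-(ethylsulfanyl)-5-oxopentanoate | CC(C)(C)[Si](C)(C)O[C@@H](CCC(=O)SCC)C(=O)OC | intermediate
32 | {2-[(2S,3S,5R)-5-[(1E)-2,6-dimethylhepta-1,5-dien-1-yl]-3-methyl-3-[(triethylsilyl)oxy]oxolan-2-yl]ethyl}(iodo)zinc | CC(C)=CCC/C(C)=C/[C@H]1C[C@](C)(O[Si](CC)(CC)CC)[C@H](CC[Zn]I)O1 | intermediate (not isolated)
33 | methyl (2S)-2-[(tert-butyldimethylsilyl)oxy]-7-[(2S,3S,5R)-5-[(1E)-2,6-dimethylhepta-1,5-dien-1-yl]-3-methyl-3-[(triethylsilyl)oxy]oxolan-2-yl]-5-oxoheptanoate | CC(C)=CCC/C(C)=C/[C@H]1C[C@](C)(O[Si](CC)(CC)CC)[C@H](CCC(=O)CC[C@H](O[Si](C)(C)C(C)(C)C)C(=O)OC)O1 | intermediate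
34 | (4S)-4-[(tert-butyldimethylsilyl)oxy]-2-{[(2S,3S,5R)-5-[(1E)-2,6-dimethylhepta-1,5-dien-1-yl]-3-methyl-3-[(triethylsilyl)oxy]oxolan-2-yl]methyl}-3-hydroxycyclohex-2-en-1-one | CC(C)=CCC/C(C)=C/[C@H]1C[C@](C)(O[Si](CC)(CC)CC)[C@H](CC2=C(O)[C@@H](O[Si](C)(C)C(C)(C)C)CCC2=O)O1 | intermediate
35 | (4S)-2-{[(2S,3S,5R)-5-[(1E)-2,6-dimethylhepta-1,5-dien-1-yl]-3-hydroxy-3-methyloxolan-2-yl]methyl}-3,4-dihydroxycyclohex-2-en-1-one (CNP0194047.1) | CC(C)=CCC/C(C)=C/[C@H]1C[C@](C)(O)[C@H](CC2=C(O)[C@@H](O)CCC2=O)O1 | target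

**Count**
Total steps: 22. Longest linear sequence: 15 steps (1, 2, 5–14, 20–22).

**Steps most likely to fail**

Step 11 (proposed new method). The borane may reduce the ketone before it hydroborates the allene, boron may go to the central allene carbon, or the allylborane may equilibrate from Z to E before ring closure; each erodes yield or the C2/C3 relationship. A weak relay from C5 would also give the 2,5-cis ring. The fallback uses known chemistry, sets out from 11 and comes back at 19. O-Allylation of 11 (NaH, allyl bromide) would give the allyl ether F1. Metalation with s-BuLi in THF at −78 °C and trapping of the (Z)-oxyallyl anion at its γ-carbon with 2-isopropoxy-4,4,5,5-tetramethyl-1,3,2-dioxaborolane (the metalation route to γ-alkoxyallylboronates) would give the isolable (Z)-γ-alkoxyallyl pinacol boronate F2. Bu4NF buffered with AcOH would remove the silyl group to give the alcohol F3, and Dess–Martin oxidation would give the keto boronate F4. On warming in toluene F4 should close by intramolecular allylboration to the cyclic borate ester F5, which is hydrolysed on aqueous work-up to 19. Here the boron is in place before the ketone exists, so no hydride reagent meets the carbonyl group.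

Step 21. Deprotonation α to the ester may epimerise C4' before ring closure, alkoxide may strip the silyl ether, or intermolecular condensation may compete. The fallback sets out from 33 and comes back at 34. Hydrolysis of the methyl ester with Me3SnOH (ClCH2CH2Cl, 70 °C) would give the acid F6, and DCC with pentafluorophenol the pentafluorophenyl ester F7. Soft enolisation with MgBr2·OEt2 and i-Pr2NEt in CH2Cl2 at rt should then acylate the ketone α-carbon intramolecularly and close the ring without any strong base.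

Step 20. Zinc insertion into the hindered primary iodide may be sluggish, and the alkylzinc may be protonated or homocoupled before transmetalation. The fallback sets out from 20 and comes back at 33, bypassing 22, 23 and 32. Hydroboration of 20 with 9-BBN gives the alkylborane 21 as in step 13. Without oxidation, 21 would be coupled in the same flask with the S-phenyl thioester F8 (from acid 30, PhSH, DCC) under Liebeskind–Srogl conditions: Pd(PPh3)4 (5 mol %), copper thiophene-2-carboxylate Cu(O2CC4H3S) (1.5 equiv), Cs2CO3, THF, 45 °C.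

**Further compounds**
F1 | step 11 | tert-butyl{[(2S,4R,5E)-6,10-dimethyl-4-(prop-2-en-1-yloxy)undeca-5,9-dien-2-yl]oxy}diphenylsilane | CC(C)=CCC/C(C)=C/[C@H](OCC=C)C[C@H](C)O[Si](c1ccccc1)(c1ccccc1)C(C)(C)C
F2 | step 11 | tert-butyl{[(2S,4R,5E)-6,10-dimethyl-4-{[(1Z)-3-(4,4,5,5-tetramethyl-1,3,2-dioxaborolan-2-yl)prop-1-en-1-yl]oxy}undeca-5,9-dien-2-yl]oxy}diphenylsilane | CC(C)=CCC/C(C)=C/[C@H](O/C=C\CB1OC(C)(C)C(C)(C)O1)C[C@H](C)O[Si](c1ccccc1)(c1ccccc1)C(C)(C)C
F3 | step 11 | (2S,4R,5E)-6,10-dimethyl-4-{[(1Z)-3-(4,4,5,5-tetramethyl-1,3,2-dioxaborolan-2-yl)prop-1-en-1-yl]oxy}undeca-5,9-dien-2-ol | CC(C)=CCC/C(C)=C/[C@H](O/C=C\CB1OC(C)(C)C(C)(C)O1)C[C@H](C)O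
F4 | step 11 | (4R,5E)-6,10-dimethyl-4-{[(1Z)-3-(4,4,5,5-tetramethyl-1,3,2-dioxaborolan-2-yl)prop-1-en-1-yl]oxy}undeca-5,9-dien-2-one | CC(C)=CCC/C(C)=C/[C@H](O/C=C\CB1OC(C)(C)C(C)(C)O1)CC(C)=O
F5 | step 11 | 2-{[(2S,3S,5R)-5-[(1E)-2,6-dimethylhepta-1,5-dien-1-yl]-2-ethenyl-3-methyloxolan-3-yl]oxy}-4,4,5,5-tetramethyl-1,3,2-dioxaborolane | CC(C)=CCC/C(C)=C/[C@H]1C[C@](C)(OB2OC(C)(C)C(C)(C)O2)[C@H](C=C)O1
F6 | step 21 | (2S)-2-[(tert-butyldimethylsilyl)oxy]-7-[(2S,3S,5R)-5-[(1E)-2,6-dimethylhepta-1,5-dien-1-yl]-3-methyl-3-[(triethylsilyl)oxy]oxolan-2-yl]-5-oxoheptanoic acid | CC(C)=CCC/C(C)=C/[C@H]1C[C@](C)(O[Si](CC)(CC)CC)[C@H](CCC(=O)CC[C@H](O[Si](C)(C)C(C)(C)C)C(=O)O)O1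
F7 | step 21 | pentafluorophenyl (2S)-2-[(tert-butyldimethylsilyl)oxy]-7-[(2S,3S,5R)-5-[(1E)-2,6-dimethylhepta-1,5-dien-1-yl]-3-methyl-3-[(triethylsilyl)oxy]oxolan-2-yl]-5-oxoheptanoate | CC(C)=CCC/C(C)=C/[C@H]1C[C@](C)(O[Si](CC)(CC)CC)[C@H](CCC(=O)CC[C@H](O[Si](C)(C)C(C)(C)C)C(=O)Oc2c(F)c(F)c(F)c(F)c2F)O1
F8 | step 20 | methyl (2S)-2-[(tert-butyldimethylsilyl)oxy]-5-oxo-5-(phenylsulfanyl)pentanoate | CC(C)(C)[Si](C)(C)O[C@@H](CCC(=O)Sc1ccccc1)C(=O)OC
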